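A flat product curve tempts one to call the reaction over. The teal run, which is the asked flask followed so far, stays near 28.0% from 80.0 min on.

| flask | substrate | reagent | temperature | remark | time |
|---|---|---|---|---|---|
| teal | 17 mM | 0.50 equiv | 5 °C | the very flask that is asked about, followed so far |  |
| blue | 34 mM | 0.50 equiv | −10 °C | run made earlier |  |
| flask | 17 mM | 0.500 equiv | 5 °C |  | 6.0 h |

| run | time / min | product / % | substrate / % |
|---|---|---|---|
| teal | 80.0 | 27 | 75 |
| teal | 150 | 26 | 72 |
| teal | 240 | 28 | 74 |
| teal | 300 | 31 | 71 |
| blue | 20.0 | 7 | 92 |
| blue | 60.0 | 21 | 80 |
| blue | 120 | 28 | 71 |
| blue | 180 | 34 | 69 |

(readings scatter by 1.5 percentage points)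

- product taken out counts as made
- the earlier runs were read with a standard deviation of 1.5 percentage points
- additions bring no volume worth counting

- birch: at 6.0 h take out 90% of the product then present, then wait 3.0 h
- oak: at 6.0 h add reagent, 100% of the amount charged, then wait 3.0 h
- larch: change nothing and wait 3.0 h more
- alder: at 6.0 h raise the temperature by 15 K, then wait 3.0 h

* product, in percent of the substrate first charged, at 6.0 h
* the remedy with the largest gain of product, or "none" below 2 percentage points (birch / oak / larch / alder / none)
* product present, with what was taken out counted in, in percent of the substrate first charged, after birch
* product present, with what was taken out counted in, in percent of the substrate first charged, after larch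

Counting one reagent per substrate, the flask was charged with 8.50 mM of reagent and the teal readings put product near 4.76 mM, so about 3.74 mM of reagent is not in product.

Two chemists read this differently. The first says substrate + reagent ⇌ product has reached equilibrium with that reagent still free, so removing product should pay, up to about 38%. The second says reagent is leaving by a second, unseen way. In this view product forms at a rate proportional to c(substrate) times c(reagent), and c(substrate) falls as it forms. If the loss is first order in c(reagent), c(reagent) cancels from the ratio of the two ways, and c(substrate) sets how reagent divides.

My own reckoning follows the second view. Call c_split the c(substrate) at which both ways take reagent equally. Then reagent lost equals c_split times ln(substrate charged / substrate left), and the plateau reads 11.4 mM. The share of fresh reagent reaching product is c(substrate)/(c(substrate) + c_split). At the plateau c(substrate) is 12.2 mM, so the share starts at 51.8%, and oak should gain somewhat under 26 percentage points. The blue run changes concentration and temperature together, so it cannot test this.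

The forecast keeps both views open and stands at 28% now, 28% after larch, 33% after birch, and oak as the best remedy, on the ground that “Fresh reagent helps under both explanations”. It expects about 20 points from oak, where my reckoning gives more.

The flask gives 30.6%, 32.6% after larch, 34.4% after birch, and oak as the best remedy, with a gain of 23 points. After birch the flask holds 1.8 points more product than after larch.

    reagent ⇌ dormant form (K = 5.90, k = 2.97 × 10⁻⁴ /s, Ea = 80.0 kJ/mol, ΔH = −54.0 kJ/mol)
    substrate + reagent ⇌ product (K = 1980 /M, k = 0.0210 /M/s, Ea = 56.0 kJ/mol, ΔH = −7.00 kJ/mol)
    (constants at 5 °C)

The first chemist's view gets its region at long times: the flask's dormant form falls from 3.38 mM at 180 min to 1.80 mM at 3600 min, while product reaches 37.6%. With the simulated substrate of 69.4%, the share reckoning gives oak 25 points at its starting share, against the simulated 23 points. The neighbouring flask with 2.00 equiv of reagent at the same temperature ends with 81.9% product and 18.1% substrate. There c_split predicts 19.4 mM of reagent outside product. The reagent charge of that neighbouring flask minus its product leaves 20.1 mM, of which 17.3 mM stands as dormant form.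

The data were generated by integration with constants of no real substance; the scatter is artificial.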